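**Retrosynthetic overview**
1. Feature used: in the seven-membered ring the diaryl ether oxygen is bonded to the ring A carbon ortho to the carbon that carries the ester carbonyl. A bromine on that carbon is activated for copper insertion, and the ester link between ring A and ring B serves as the tether.
2. Target (R)-lactol ⇐ (R)-lactol acetate ⇐ racemic lactol (lipase acylation with racemisation in situ, then base-free deacetylation) ⇐ depsidone carrying CHO and CO2Bn on ring B (hydrogenolysis, spontaneous lactol closure).
3. Depsidone ⇐ 2-bromo depside, by intramolecular copper-mediated C–O coupling of the formyl-flanked ring B phenol with the ring A C–Br bond.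
4. Depside ⇐ ring A acid (from creosol: acetate, formylation para to OMe, bromination ortho to OH, benzylation, oxidation) + ring B formyl catechol benzyl ester (from 2,4-dihydroxy-3-methylbenzoic acid: Elbs hydroxylation, benzyl ester, formylation).
5. Ring order: both benzene rings are bought; the seven-membered dioxepinone ring is closed first (key step), the five-membered lactol ring last.

Key step: step 11

Assumption: the lactol carbon epimerises by ring–chain tautomerism when base or water is present, so the (R) centre is set last by enzyme-controlled acylation, and the lipase is taken to be the one that acylates the (R)-lactol in a short screen.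

**Route**

Step 1
Reactants: 1 creosol (2-methoxy-4-methylphenol)
Product: 2 2-methoxy-4-methylphenyl acetate
Conditions: Ac2O, pyridine, DMAP (cat.), CH2Cl2, 0 °C to rt
Reagents that add atoms: acetic anhydride, CC(=O)OC(C)=O
Why: O-acetylation (acyl transfer) masks the phenol as a weak donor so that the methoxy group directs the next substitution.

Step 2
Reactants: 2 2-methoxy-4-methylphenyl acetate
Product: 4 5-formyl-2-methoxy-4-methylphenyl acetate, via α-chloro ether 3 (not isolated)
Conditions: Cl2CHOMe, TiCl4, CH2Cl2, −10 to 0 °C; then ice-cold aq. HCl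
Reagents that add atoms: dichloromethyl methyl ether, COC(Cl)Cl; water, O
Why: Rieche formylation is an electrophilic aromatic substitution that should go to the carbon para to OMe and ortho to CH3, the most activated open site once the phenol is an acetate, and the α-chloro ether is hydrolysed to the aldehyde on work-up.

Step 3
Reactants: 4 5-formyl-2-methoxy-4-methylphenyl acetate
Product: 5 5-hydroxy-4-methoxy-2-methylbenzaldehyde
Conditions: K2CO3 (0.2 equiv), MeOH, rt
Reagents that add atoms: none
Why: Carbonate-catalysed methanolysis (transesterification) cleaves the aryl acetate under conditions that leave the aldehyde alone.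

Step 4
Reactants: 5 5-hydroxy-4-methoxy-2-methylbenzaldehyde
Product: 6 2-bromo-3-hydroxy-4-methoxy-6-methylbenzaldehyde
Conditions: Br2, NaOAc, Fe powder (cat.), AcOH, rt
Reagents that add atoms: bromine, BrBr
Why: Electrophilic aromatic bromination is directed ortho to the free phenol, as in the known bromination of isovanillin at its 2-position, and here the para position is blocked by the methyl group.

Step 5
Reactants: 6 2-bromo-3-hydroxy-4-methoxy-6-methylbenzaldehyde
Product: 7 3-(benzyloxy)-2-bromo-4-methoxy-6-methylbenzaldehyde
Conditions: BnBr, K2CO3, DMF, 50 °C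
Reagents that add atoms: benzyl bromide, BrCc1ccccc1
Why: Williamson ether synthesis on the phenoxide protects the ring A phenol for the oxidation and coupling steps.

Step 6
Reactants: 7 3-(benzyloxy)-2-bromo-4-methoxy-6-methylbenzaldehyde
Product: 8 3-(benzyloxy)-2-bromo-4-methoxy-6-methylbenzoic acid
Conditions: NaClO2, NaH2PO4, 2-methyl-2-butene, t-BuOH/H2O, rt
Reagents that add atoms: sodium chlorite, [Na+].[O-]Cl=O
Why: Pinnick oxidation converts the hindered aryl aldehyde into the acid without touching the aryl bromide or benzyl ether, with 2-methyl-2-butene trapping the hypochlorous acid.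

Step 7
Reactants: 9 2,4-dihydroxy-3-methylbenzoic acid
Product: 11 2,4,5-trihydroxy-3-methylbenzoic acid, via aryl sulfate 10 (not isolated)
Conditions: K2S2O8, aq. NaOH, 5 to 20 °C; then HCl to pH 1, 80 °C
Reagents that add atoms: potassium peroxodisulfate, [K+].[K+].[O-]S(=O)(=O)OOS(=O)(=O)[O-]
Why: In the Elbs persulfate oxidation the phenolate attacks peroxodisulfate through the one free carbon para to the 2-oxide (and ortho to the 4-oxide), and acid hydrolysis of the aryl sulfate releases the new phenol.

Step 8
Reactants: 11 2,4,5-trihydroxy-3-methylbenzoic acid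
Product: 12 benzyl 2,4,5-trihydroxy-3-methylbenzoate
Conditions: BnBr (1.05 equiv), KHCO3, degassed DMF, rt, argon
Reagents that add atoms: benzyl bromide, BrCc1ccccc1
Why: SN2 alkylation of the carboxylate, the only group ionised by hydrogen carbonate, gives the benzyl ester while the three phenols stay free.

Step 9
Reactants: 12 benzyl 2,4,5-trihydroxy-3-methylbenzoate
Product: 14 benzyl 2-formyl-3,4,6-trihydroxy-5-methylbenzoate, via α-chloro ether 13 (not isolated)
Conditions: Cl2CHOMe, TiCl4, CH2Cl2, −10 °C to rt; then aq. HCl
Reagents that add atoms: dichloromethyl methyl ether, COC(Cl)Cl; water, O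
Why: Rieche formylation through the titanium phenoxide is an ortho-directed electrophilic substitution, and the only unsubstituted ring carbon lies ortho to a phenol oxygen and para to the methyl group, so only one regioisomer can form.

Step 10
Reactants: 8 3-(benzyloxy)-2-bromo-4-methoxy-6-methylbenzoic acid; 14 benzyl 2-formyl-3,4,6-trihydroxy-5-methylbenzoate
Product: 16 benzyl 4-{[3-(benzyloxy)-2-bromo-4-methoxy-6-methylbenzoyl]oxy}-2-formyl-3,6-dihydroxy-5-methylbenzoate (the depside), via mixed anhydride 15 (not isolated)
Conditions: (CF3CO)2O, toluene, rt; then brief aq. NaHCO3 wash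
Reagents that add atoms: none
Why: Depside esterification through the mixed trifluoroacetic anhydride suits a 2,6-disubstituted benzoic acid, and it should acylate the one phenol not hydrogen-bonded to a carbonyl (the OH para to the benzyl ester), which also gives the more stable isomer because the OH···O=CH chelate is kept.

Step 11
Reactants: 16 the depside
Product: 17 benzyl 4-(benzyloxy)-6-formyl-8-hydroxy-3-methoxy-1,9-dimethyl-11-oxo-11H-dibenzo[b,e][1,4]dioxepine-7-carboxylate (the depsidone)
Conditions: CuI (20 mol %), N,N-dimethylglycine (40 mol %), Cs2CO3 (2.5 equiv), 4 Å molecular sieves, degassed 1,4-dioxane, 90 °C, argon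
Reagents that add atoms: none
Why: Cs2CO3 ionises the ring B phenol next to the formyl group, the phenoxide binds ligated monovalent copper, the copper adds oxidatively into the ring A C–Br bond ortho to the depside carbonyl (an aryl trivalent copper species, helped by carbonyl coordination), and C–O reductive elimination releases the diaryl ether and monovalent copper. The closest known reaction is the amino-acid-promoted intramolecular Ullmann diaryl ether synthesis between an ortho-halobenzoate and a phenol; N,N-dimethylglycine is chosen because it has no N–H to condense with the aldehyde. The seven-membered dioxepinone ring closes by this reductive elimination from an eight-membered copper chelate that the ester tether preorganises, so two di-ortho-substituted partners that would couple poorly between molecules react intramolecularly. No stereocenter is formed. The step needs site selectivity between the two catechol oxygens, since a 1,2-acyl shift followed by coupling would give the isomeric depsidone: the oxygen next to the formyl group is held as the chelated phenol or the formyl-conjugated phenoxide, so the aroyl group should rest on the oxygen para to the benzyl ester, and sparingly soluble Cs2CO3 in dioxane keeps the phenoxide concentration low. The third OH is chelated to the benzyl ester and cannot reach the bromide, and dry, air-free conditions protect the aryl ester and the para-dihydroxy pattern of ring B.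

Step 12
Reactants: 17 the depsidone
Product: 19 racemic lactol (1,4,11-trihydroxy-10-methoxy-5,8-dimethyl-1H-isobenzofuro[4,5-b][1,4]benzodioxepine-3,7-dione), via formyl acid 18 (not isolated)
Conditions: H2 (1 atm), 10% Pd/C, EtOAc/THF, rt, stopped after uptake of 2 equiv
Reagents that add atoms: none
Why: Catalytic hydrogenolysis cleaves the benzyl ester and the benzyl aryl ether, and the freed 2-formylbenzoic acid closes by ring–chain tautomerism to the 3-hydroxyphthalide, whose stereocenter forms without control (racemic).

Step 13
Reactants: 19 racemic lactol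
Product: 20 (R)-lactol acetate, (1R)-4,11-dihydroxy-10-methoxy-5,8-dimethyl-3,7-dioxo-1,3-dihydroisobenzofuro[4,5-b][1,4]benzodioxepin-1-yl acetate
Conditions: immobilised Burkholderia cepacia lipase, vinyl acetate (5 equiv), Et3N (0.2 equiv), 2-MeTHF, 35 °C
Reagents that add atoms: vinyl acetate, CC(=O)OC=C
Why: In this lipase-catalysed acylative dynamic kinetic resolution, of the kind practised on γ-hydroxybutenolides, Et3N racemises the lactol through the open formyl carboxylate while the enzyme pocket acylates only the (R)-lactol, so the enzyme sets the stereocenter and all material can funnel to the (R)-acetate.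

Step 14
Reactants: 20 (R)-lactol acetate
Product: 21 the target, (1R)-1,4,11-trihydroxy-10-methoxy-5,8-dimethyl-1H-isobenzofuro[4,5-b][1,4]benzodioxepine-3,7-dione
Conditions: immobilised Burkholderia cepacia lipase, n-BuOH (10 equiv), 2-MeTHF/MTBE, 0 to 20 °C, no base; filter, concentrate cold
Reagents that add atoms: none
Why: Lipase-catalysed alcoholysis cleaves the acetate at its acyl C–O bond, so the C–O bond at the stereocenter is untouched (retention), the same enzyme again prefers the (R)-ester, and the absence of base and water keeps the lactol closed.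

**Compound list**
1 | creosol (2-methoxy-4-methylphenol) | COc1cc(C)ccc1O | starting material
2 | 2-methoxy-4-methylphenyl acetate | COc1cc(C)ccc1OC(C)=O | intermediate
3 | 5-[chloro(methoxy)methyl]-2-methoxy-4-methylphenyl acetate (not isolated) | COc1cc(C)c(C(Cl)OC)cc1OC(C)=O | intermediate
4 | 5-formyl-2-methoxy-4-methylphenyl acetate | COc1cc(C)c(C=O)cc1OC(C)=O | intermediate
5 | 5-hydroxy-4-methoxy-2-methylbenzaldehyde | COc1cc(C)c(C=O)cc1O | intermediate
6 | 2-bromo-3-hydroxy-4-methoxy-6-methylbenzaldehyde | COc1cc(C)c(C=O)c(Br)c1O | intermediate
7 | 3-(benzyloxy)-2-bromo-4-methoxy-6-methylbenzaldehyde | COc1cc(C)c(C=O)c(Br)c1OCc1ccccc1 | intermediate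
8 | 3-(benzyloxy)-2-bromo-4-methoxy-6-methylbenzoic acid | COc1cc(C)c(C(=O)O)c(Br)c1OCc1ccccc1 | intermediate
9 | 2,4-dihydroxy-3-methylbenzoic acid | Cc1c(O)ccc(C(=O)O)c1O | starting material
10 | 2,4-dihydroxy-3-methyl-5-(sulfooxy)benzoic acid (present as its salt, not isolated) | Cc1c(O)c(OS(=O)(=O)O)cc(C(=O)O)c1O | intermediate
11 | 2,4,5-trihydroxy-3-methylbenzoic acid | Cc1c(O)c(O)cc(C(=O)O)c1O | intermediate
12 | benzyl 2,4,5-trihydroxy-3-methylbenzoate | Cc1c(O)c(O)cc(C(=O)OCc2ccccc2)c1O | intermediate
13 | benzyl 2-[chloro(methoxy)methyl]-3,4,6-trihydroxy-5-methylbenzoate (as titanium phenoxide, not isolated) | Cc1c(O)c(O)c(C(Cl)OC)c(C(=O)OCc2ccccc2)c1O | intermediate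
14 | benzyl 2-formyl-3,4,6-trihydroxy-5-methylbenzoate | Cc1c(O)c(O)c(C=O)c(C(=O)OCc2ccccc2)c1O | intermediate
15 | 3-(benzyloxy)-2-bromo-4-methoxy-6-methylbenzoic trifluoroacetic anhydride (not isolated) | COc1cc(C)c(C(=O)OC(=O)C(F)(F)F)c(Br)c1OCc1ccccc1 | intermediate
16 | benzyl 4-{[3-(benzyloxy)-2-bromo-4-methoxy-6-methylbenzoyl]oxy}-2-formyl-3,6-dihydroxy-5-methylbenzoate (depside) | COc1cc(C)c(C(=O)Oc2c(C)c(O)c(C(=O)OCc3ccccc3)c(C=O)c2O)c(Br)c1OCc1ccccc1 | intermediate
17 | benzyl 4-(benzyloxy)-6-formyl-8-hydroxy-3-methoxy-1,9-dimethyl-11-oxo-11H-dibenzo[b,e][1,4]dioxepine-7-carboxylate (depsidone) | COc1cc(C)c2c(c1OCc1ccccc1)Oc1c(C=O)c(C(=O)OCc3ccccc3)c(O)c(C)c1OC2=O | intermediate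
18 | 6-formyl-4,8-dihydroxy-3-methoxy-1,9-dimethyl-11-oxo-11H-dibenzo[b,e][1,4]dioxepine-7-carboxylic acid (not isolated) | COc1cc(C)c2c(c1O)Oc1c(C=O)c(C(=O)O)c(O)c(C)c1OC2=O | intermediate
19 | racemic 1,4,11-trihydroxy-10-methoxy-5,8-dimethyl-1H-isobenzofuro[4,5-b][1,4]benzodioxepine-3,7-dione | COc1cc(C)c2c(c1O)Oc1c(c(C)c(O)c3c1C(O)OC3=O)OC2=O | intermediate
20 | (1R)-4,11-dihydroxy-10-methoxy-5,8-dimethyl-3,7-dioxo-1,3-dihydroisobenzofuro[4,5-b][1,4]benzodioxepin-1-yl acetate | COc1cc(C)c2c(c1O)Oc1c(c(C)c(O)c3c1[C@H](OC(C)=O)OC3=O)OC2=O | intermediate
21 | (1R)-1,4,11-trihydroxy-10-methoxy-5,8-dimethyl-1H-isobenzofuro[4,5-b][1,4]benzodioxepine-3,7-dione | COc1cc(C)c2c(c1O)Oc1c(c(C)c(O)c3c1[C@H](O)OC3=O)OC2=O | target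

**Step count**
Total: 14 steps. Longest linear sequence: 11 steps (steps 1–6 and 10–14); the ring B branch (steps 7–9) joins at step 10.

**Three steps most likely to fail**

Step 11 (key step). The aroyl group may migrate from one catechol oxygen to the other before the C–O bond forms, so that the ring closes through the wrong oxygen. Carbonate may also cleave the aryl ester at 90 °C, traces of air with copper may oxidise the para-dihydroxy pattern of ring B, or the bromine may be lost reductively. The fallback forms the ether bond first and the lactone second; it sets out from 14 and 8 and returns at 19. Compound 14 is benzylated once, at the unchelated phenol para to the ester (BnBr 1 equiv, K2CO3 1 equiv, acetone), to give benzyl 4-(benzyloxy)-2-formyl-3,6-dihydroxy-5-methylbenzoate F1. Compound 8 is converted into benzyl 3-(benzyloxy)-2-bromo-4-methoxy-6-methylbenzoate F2 (BnBr, K2CO3, DMF). An intermolecular Ullmann etherification (CuI, picolinic acid, K3PO4, DMSO, 90 °C) at the more acidic, formyl-flanked phenol of F1 should give benzyl 3-(benzyloxy)-2-[6-(benzyloxy)-3-(benzyloxycarbonyl)-2-formyl-4-hydroxy-5-methylphenoxy]-4-methoxy-6-methylbenzoate F3, which has no acyl group that could migrate. Hydrogenolysis (H2, Pd/C, EtOAc/THF) removes the four benzyl groups and gives the seco acid F4, with ring B closed as the lactol. Lactonisation of the ring A acid onto the neighbouring ring B phenol (DCC, CH2Cl2/THF, high dilution), the classical depsidone closure, then gives 19.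

Step 9. Electrophilic attack may be too slow at a carbon that lies next to the ester, the Lewis acid may cleave the benzyl ester, or the hydroquinone may oxidise during work-up. The fallback is a directed metalation; it sets out from 12 and returns at 14. The three phenols are protected (MOMCl, NaH, DMF, 0 °C, argon) to give benzyl 2,4,5-tris(methoxymethoxy)-3-methylbenzoate F5. TMPMgCl·LiCl (THF, 0 °C to rt) should magnesiate the single ring C–H, which lies between the ester and a methoxymethoxy group, and quenching with DMF gives benzyl 2-formyl-3,4,6-tris(methoxymethoxy)-5-methylbenzoate F6. TFA in CH2Cl2 at 0 °C to rt removes the three acetal groups and gives 14.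

Step 13. The lipase may discriminate the enantiomers poorly, may acylate a phenol, or racemisation may be slower than acylation, so that only a plain kinetic resolution results; the configuration may also erode when the lactol is set free in step 14. The fallback is a physical resolution; it sets out from 19 and returns at 21, bypassing steps 13 and 14. The enantiomers of 19 are separated by preparative supercritical-fluid chromatography on an immobilised amylose-based chiral phase (CO2/MeOH with 0.1% formic acid, column kept cold). The (R) fraction is 21, and the (S) fraction is racemised with a trace of Et3N and resubmitted. This fallback makes no new compound (F0).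

**Further compounds**
F1 | step 11 | benzyl 4-(benzyloxy)-2-formyl-3,6-dihydroxy-5-methylbenzoate | Cc1c(OCc2ccccc2)c(O)c(C=O)c(C(=O)OCc2ccccc2)c1O
F2 | step 11 | benzyl 3-(benzyloxy)-2-bromo-4-methoxy-6-methylbenzoate | COc1cc(C)c(C(=O)OCc2ccccc2)c(Br)c1OCc1ccccc1
F3 | step 11 | benzyl 3-(benzyloxy)-2-[6-(benzyloxy)-3-(benzyloxycarbonyl)-2-formyl-4-hydroxy-5-methylphenoxy]-4-methoxy-6-methylbenzoate | COc1cc(C)c(C(=O)OCc2ccccc2)c(Oc2c(C=O)c(C(=O)OCc3ccccc3)c(O)c(C)c2OCc2ccccc2)c1OCc1ccccc1
F4 | step 11 | seco acid, racemic 3-hydroxy-4-methoxy-6-methyl-2-[(3,5,7-trihydroxy-6-methyl-1-oxo-1,3-dihydro-2-benzofuran-4-yl)oxy]benzoic acid | COc1cc(C)c(C(=O)O)c(Oc2c(O)c(C)c(O)c3c2C(O)OC3=O)c1O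
F5 | step 9 | benzyl 2,4,5-tris(methoxymethoxy)-3-methylbenzoate | Cc1c(OCOC)c(OCOC)cc(C(=O)OCc2ccccc2)c1OCOC
F6 | step 9 | benzyl 2-formyl-3,4,6-tris(methoxymethoxy)-5-methylbenzoate | Cc1c(OCOC)c(OCOC)c(C=O)c(C(=O)OCc2ccccc2)c1OCOC
F0 | step 13 | none | none
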